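## Analysis of the target

The target is a C12 chain, numbered here from the lactone carbonyl C1 to the methyl C12. It is folded into a 5,6-dihydro-2H-pyran-2-one (O, C1–C5) and a 2,5-disubstituted tetrahydrofuran (O, C7–C10). The two rings are joined through the carbinol C6, and the C11 oxygen carries a (Z)-p-coumarate.

There are five stereocentres: C5 (R), C6 (S), C7 (R), C10 (S) and C11 (S). C5/C6 are erythro, C6/C7 and C10/C11 are threo, and C7/C10 are cis across the tetrahydrofuran.

The sensitive groups are the Z-cinnamate, the free phenol and the unsaturated δ-lactone. The Z-cinnamate goes to E under light, by reversible conjugate addition, or when the free acid is activated. The lactone is a Michael acceptor and opens or eliminates under base.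

C6 and C11 are both secondary carbinols in similar surroundings, yet only C11 is acylated. They must be told apart by design, not by a late selective acylation.

The strategy rests on the ring bond C7–C8, which lies next to the ring oxygen. C7 can therefore enter as the O–CH2 group of an acyclic ether, and a carbene at C8 attacks one of its C–H bonds. A carbonyl at C9 is the temporary handle that makes the carbene accessible. The other four stereocentres must be in place before the ring closes: C5/C6 come from a 2-deoxypentose and C10/C11 from a syn-aldol.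

## Retrosynthetic reasoning

The last bonds formed are the lactone O–C1 bond and the free C5/C6 diol. Target 33 is traced through the open dihydroxy ester 32 to the acetonide-protected methyl Z-enoate 31. Cutting here keeps the C6 hydroxyl masked until the coumarate is already on C11, so no selective acylation is needed. The forward step must hydrolyse the acetal and let the C5 hydroxyl close the six-membered lactone on the Z-ester.

The cinnamate Cα=Cβ bond of 31 is cut next, through the aryl silyl ether 30, to aldehyde 29 and the C11 phosphonoacetate 28. Ester 28 comes from alcohol 26 and acid 27, and 26 from silyl ether 25. Building the Z-alkene on the substrate avoids activating a free Z-cinnamic acid, where the acyl-transfer catalyst can add and leave again and so erode the geometry.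

The C2=C3 bond of 25 is cut to the C3 aldehyde 23 and phosphonate 24. Aldehyde 23 is the ozonolysis product, through ozonide 22, of the terminal alkene 21. Carrying C3 as the end of an allyl group removes one protecting group from the sequence and unmasks the aldehyde in one step.

In 21 the C9 position is a plain methylene. It is traced through thiocarbonyl derivative 20 and alcohol 19 to ketone 18, which still holds the oxygen that made ring closure possible.

Ketone 18 is opened at the C7–C8 bond to diazoketone 17. This is the only ring C–C bond whose cleavage leaves a simple acyclic ether with both oxygenated halves intact. The cis-ring problem then becomes the functionalisation of one O–CH2 group under the control of C10.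

Diazoketone 17 is cut at C8–C9 to acid 15 (through mixed anhydride 16), the C8 carbon coming from diazomethane.

Acid 15 goes back through 13 to aldol 12, and the C10–C11 bond is cut to imide 8 and acetaldehyde 9 (through 10 and 11). The aldol creates the C11 hydroxyl as the only free hydroxyl, so its silylation is unambiguous, and it sets both centres with the ether already in place. Attaching a ready-made C9–C12 unit by O-alkylation would need regioselective protection of a vicinal diol and an alkoxide beside a silyl ether, which invites silyl migration.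

Imide 8 is cut at the N-acyl bond to acid 5 and auxiliary 6 (through 7). Acid 5 is cut at the O–C10 ether bond to alcohol 3 and bromoacetic acid 4.

Alcohol 3 is traced by a Wittig disconnection to lactol 2 and then to 2-deoxy-L-ribose 1. The erythro diol of 1 becomes C5/C6 unchanged, and opening the lactol frees the C7 hydroxyl without any differentiation of chain ends.

## Alternatives that were turned down

Alternative 1: The ring is not closed but taken from a meso bicycle. The C5=C6 alkene and the C10–C11 bond are traced to the strained alkene of 7-oxabicyclo[2.2.1]hept-2-ene A1 and to 4-(4-methoxybenzyloxy)but-1-ene A2. A chiral ruthenium alkylidene, RuCl2(NHC*)(=CH-2-iPrOC6H4), opens A1 and cross-couples one end with A2, giving (2R,5S)-2-[(E)-4-(4-methoxybenzyloxy)but-1-enyl]-5-vinyltetrahydrofuran A3.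
- For: the cis relationship of C7 and C10 is fixed by the bicycle and cannot leak; the step is catalytic and the precursor is trivial. On ring geometry this is stronger than the chosen route, where cis selectivity rests on a transition-state preference.
- Against: A3 carries none of the three carbinol centres. The E-alkene needs a net anti dihydroxylation to reach the erythro C5/C6 pair, since syn dihydroxylation gives threo. The vinyl group needs a Markovnikov oxygenation with control at C11, and the two alkenes must be told apart. Enantioselection with an unbiased terminal alkene, E/Z control and oligomerisation add uncertainty.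
- Comparison: the chosen strategy spends more steps before the ring closes, but brings C5, C6, C10 and C11 into the key step already fixed.

Alternative 2: Both ring C–O bonds and the flanking C6–O and C11–O bonds are cut at once, back to the (2E,6E)-octa-2,6-dienoyl bornane-10,2-sultam A4. KMnO4 in buffered acetone adds across both alkenes through a cyclic manganate ester and gives the cis-tetrahydrofuran diol A5, the sultam choosing the face.
- For: four of the five stereocentres and the ring arise in one step from a short diene, and the threo–cis–threo pattern follows from the syn-addition mechanism. On stereocentre and step economy this is stronger than the chosen route.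
- Against: in A5 the C6 and C11 hydroxyls are both free, so the differentiation problem returns at once. C5 is still an acyl carbon and must be set by a reagent-controlled addition to an epimerisable α-oxygenated aldehyde, erythro to C6 and so against chelation control. Permanganate cyclisations are prone to over-oxidation, and the face selection rests on a remote auxiliary.
- Comparison: the chosen strategy offers C5/C6 unchanged from the chiral pool, C10/C11 from a selective aldol, and hydroxyls that are differentiated from the moment they appear.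

Alternative 3: Here the lactone is the ring that is disconnected. C4–C5 and O–C1 are cut to the tetrahydrofuran aldehyde A6 and (E)-1-methoxybuta-1,3-diene A7. A chiral Schiff-base chromium chloride, Cr(L*)Cl (trivalent chromium), activates the aldehyde for a hetero-Diels–Alder reaction that gives the cis-2-methoxy-5,6-dihydro-2H-pyran A8, a masked lactone.
- For: C5 is set by the catalyst and the six-membered ring forms in one step. In A8 the C6 and C11 oxygens already carry different protecting groups, which is better than any plan that acylates a diol selectively.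
- Against: the reaction addresses the easy ring. A6, with the cis-tetrahydrofuran and four stereocentres, must still be made. A6 is α-branched, α-oxygenated and epimerisable at C6, a slow and possibly mismatched partner for a mono-oxygenated diene. The acetal needs hydrolysis and oxidation to become the lactone.
- Comparison: in the chosen route the lactone costs three routine operations from a terminal alkene, with C5 from the chiral pool, so this step would not shorten it.

Key step: step 9

Assumption: the phosphonoacetic acid 27, like 24 and 29, is bought; carbons are numbered C1 (lactone carbonyl) to C12 (methyl) in every compound.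

## Steps

Step 1
Reactants: 1 2-deoxy-L-ribose
Product: 2 3,4-O-isopropylidene-2-deoxy-L-erythro-pentopyranose (lactol, anomeric mixture)
Conditions: 2-methoxypropene, pyridinium p-toluenesulfonate (cat.), EtOAc, 0 °C to rt
Reagents that add atoms: 2-methoxypropene, COC(C)=C
Why: Kinetic acetalisation under mild acid should take the cis-3,4-diol of the pyranose form, the only vicinal cis-diol available, and leave the lactol free; no stereocentre is touched.

Step 2
Reactants: 2 3,4-O-isopropylidene-2-deoxy-L-erythro-pentopyranose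
Product: 3 [(4S,5R)-2,2-dimethyl-5-(prop-2-en-1-yl)-1,3-dioxolan-4-yl]methanol
Conditions: Ph3PCH3Br, KOtBu (excess), THF, 0 °C to rt
Reagents that add atoms: methyltriphenylphosphonium bromide, C[P+](c1ccccc1)(c1ccccc1)c1ccccc1.[Br-]
Why: Wittig methylenation of the open-chain aldehyde in equilibrium with the lactol should give the terminal alkene and free the C7 hydroxyl, so the two chain ends are differentiated without a protecting group; excess ylide is used because the lactol hydroxyl consumes base.

Step 3
Reactants: 3 [(4S,5R)-2,2-dimethyl-5-(prop-2-en-1-yl)-1,3-dioxolan-4-yl]methanol; 4 bromoacetic acid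
Product: 5 2-{[(4S,5R)-2,2-dimethyl-5-(prop-2-en-1-yl)-1,3-dioxolan-4-yl]methoxy}acetic acid
Conditions: NaH (3 equiv), THF, 0 °C to rt; aq. HCl to pH 3
Reagents that add atoms: none
Why: Williamson ether synthesis: the sodium alkoxide of 3 displaces bromide from sodium bromoacetate and forms the O–C10 bond of the future ring ether; the primary halide next to a carboxylate cannot eliminate.

Step 4
Reactants: 5 2-{[(4S,5R)-2,2-dimethyl-5-(prop-2-en-1-yl)-1,3-dioxolan-4-yl]methoxy}acetic acid; 6 (R)-4-benzyl-1,3-oxazolidin-2-one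
Product: 8 (4R)-4-benzyl-3-(2-{[(4S,5R)-2,2-dimethyl-5-(prop-2-en-1-yl)-1,3-dioxolan-4-yl]methoxy}acetyl)-1,3-oxazolidin-2-one, via mixed pivalic anhydride 7 (not isolated)
Conditions: t-BuCOCl, Et3N, THF, −20 °C; then 6, LiCl, −20 °C to rt
Reagents that add atoms: pivaloyl chloride, CC(C)(C)C(Cl)=O (its atoms stay in 7 only)
Why: N-acylation of the oxazolidinone through the mixed pivalic anhydride is the standard entry to N-glycolyl imides and avoids an acid chloride that would endanger the acetonide.

Step 5
Reactants: 8 (4R)-4-benzyl-3-(2-{[(4S,5R)-2,2-dimethyl-5-(prop-2-en-1-yl)-1,3-dioxolan-4-yl]methoxy}acetyl)-1,3-oxazolidin-2-one; 9 acetaldehyde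
Product: 12 (4R)-4-benzyl-3-[(2R,3S)-2-{[(4S,5R)-2,2-dimethyl-5-(prop-2-en-1-yl)-1,3-dioxolan-4-yl]methoxy}-3-hydroxybutanoyl]-1,3-oxazolidin-2-one, via dibutylboron Z-enolate 10 (not isolated), via dibutylboron aldolate 11 (not isolated)
Conditions: Bu2BOTf, Et3N, CH2Cl2, −78 to 0 °C; then 9, −78 to 0 °C; pH 7 buffer, MeOH, 30% H2O2, 0 °C
Reagents that add atoms: dibutylboron triflate, CCCCB(CCCC)OS(=O)(=O)C(F)(F)F (its atoms stay in 10 and 11 only)
Why: Evans syn-aldol: the Z boron enolate 10 adds to acetaldehyde through a closed chair transition state on the face away from the benzyl group of the (R)-auxiliary, which sets C10 and C11 together in the threo relationship and absolute sense of the target.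

Step 6
Reactants: 12 (4R)-4-benzyl-3-[(2R,3S)-2-{[(4S,5R)-2,2-dimethyl-5-(prop-2-en-1-yl)-1,3-dioxolan-4-yl]methoxy}-3-hydroxybutanoyl]-1,3-oxazolidin-2-one
Product: 13 (4R)-4-benzyl-3-[(2R,3S)-3-[(tert-butyldimethylsilyl)oxy]-2-{[(4S,5R)-2,2-dimethyl-5-(prop-2-en-1-yl)-1,3-dioxolan-4-yl]methoxy}butanoyl]-1,3-oxazolidin-2-one
Conditions: TBSOTf, 2,6-lutidine, CH2Cl2, −78 to 0 °C
Reagents that add atoms: tert-butyldimethylsilyl triflate, CC(C)(C)[Si](C)(C)OS(=O)(=O)C(F)(F)F
Why: Silylation of the only free hydroxyl, so no regiochemical question arises; a bulky, weakly basic silyl ether is chosen because it should stay inert toward the carbene in step 9.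

Step 7
Reactants: 13 (4R)-4-benzyl-3-[(2R,3S)-3-[(tert-butyldimethylsilyl)oxy]-2-{[(4S,5R)-2,2-dimethyl-5-(prop-2-en-1-yl)-1,3-dioxolan-4-yl]methoxy}butanoyl]-1,3-oxazolidin-2-one
Product: 15 (2R,3S)-3-[(tert-butyldimethylsilyl)oxy]-2-{[(4S,5R)-2,2-dimethyl-5-(prop-2-en-1-yl)-1,3-dioxolan-4-yl]methoxy}butanoic acid, via peroxy acid 14 (not isolated)
Conditions: LiOH, 30% H2O2, THF/H2O, 0 °C; then Na2SO3; aq. HCl to pH 3, 0 °C
Reagents that add atoms: hydrogen peroxide, OO
Why: Hydroperoxide attacks the exocyclic imide carbonyl selectively; sulfite reduces peroxy acid 14 to acid 15 and the auxiliary is released, without epimerisation at C10.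

Step 8
Reactants: 15 (2R,3S)-3-[(tert-butyldimethylsilyl)oxy]-2-{[(4S,5R)-2,2-dimethyl-5-(prop-2-en-1-yl)-1,3-dioxolan-4-yl]methoxy}butanoic acid
Product: 17 (3R,4S)-4-[(tert-butyldimethylsilyl)oxy]-1-diazo-3-{[(4S,5R)-2,2-dimethyl-5-(prop-2-en-1-yl)-1,3-dioxolan-4-yl]methoxy}pentan-2-one, via mixed isobutyl carbonic anhydride 16 (not isolated)
Conditions: i-BuOCOCl, Et3N, Et2O, −20 °C; then CH2N2 (excess), Et2O, 0 °C to rt
Reagents that add atoms: isobutyl chloroformate, CC(C)COC(Cl)=O (its atoms stay in 16 only); diazomethane, C=[N+]=[N-]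
Why: Acylation of diazomethane by the mixed carbonic anhydride gives the α-diazoketone under near-neutral conditions that acetonide, silyl ether and the unactivated alkene tolerate; C8 enters here.

Step 9
Reactants: 17 (3R,4S)-4-[(tert-butyldimethylsilyl)oxy]-1-diazo-3-{[(4S,5R)-2,2-dimethyl-5-(prop-2-en-1-yl)-1,3-dioxolan-4-yl]methoxy}pentan-2-one
Product: 18 (2R,5R)-2-{(1S)-1-[(tert-butyldimethylsilyl)oxy]ethyl}-5-[(4S,5R)-2,2-dimethyl-5-(prop-2-en-1-yl)-1,3-dioxolan-4-yl]oxolan-3-one (2,5-cis)
Conditions: Rh2(OAc)4 (2 mol %), CH2Cl2, slow addition at high dilution, rt to 40 °C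
Reagents that add atoms: none
Why: Rh2(OAc)4 (divalent rhodium) should expel N2 from 17 and give an electrophilic metal carbene at C8, which inserts into one C7–H bond through a three-centre transition state with hydride-transfer character; the closest known reaction type is the dirhodium-catalysed C–H insertion of α-alkoxy diazoketones next to the ether oxygen, which gives cis-2,5-disubstituted 3(2H)-furanones. The C7–C8 bond and the five-membered ring (O, C7, C8, C9, C10) form in one event as a 1,5-insertion. The new stereocentre C7 is controlled by C10: in the envelope-like transition state the C10 side chain and the dioxolane on C7 both take pseudo-equatorial positions, which places them cis. Site selectivity is needed against the C6–H bond (1,6-insertion), against ylide formation at the silyl ether or acetal oxygens, and against the remote alkene. It should come from the ring-size preference of the insertion, from the lone pair of the ether oxygen that stabilises positive charge at C7, from the low basicity of the hindered silyl ether, and from high dilution, which suppresses bimolecular cyclopropanation and carbene dimerisation. The C7–H bonds are β to the acetal oxygen at C6 and so less hydridic than in a simple alkyl ether, which is the main uncertainty. C10, now α to a ketone, is not touched under these neutral conditions, and 18 is reduced without delay.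

Step 10
Reactants: 18 (2R,5R)-2-{(1S)-1-[(tert-butyldimethylsilyl)oxy]ethyl}-5-[(4S,5R)-2,2-dimethyl-5-(prop-2-en-1-yl)-1,3-dioxolan-4-yl]oxolan-3-one
Product: 19 (2S,5R)-2-{(1S)-1-[(tert-butyldimethylsilyl)oxy]ethyl}-5-[(4S,5R)-2,2-dimethyl-5-(prop-2-en-1-yl)-1,3-dioxolan-4-yl]oxolan-3-ol (either C3 epimer)
Conditions: NaBH4, MeOH, −40 to 0 °C
Reagents that add atoms: none
Why: Hydride reduction of the ketone; the configuration at C9 is irrelevant because this oxygen is removed, and the low temperature limits epimerisation at C10.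

Step 11
Reactants: 19 (2S,5R)-2-{(1S)-1-[(tert-butyldimethylsilyl)oxy]ethyl}-5-[(4S,5R)-2,2-dimethyl-5-(prop-2-en-1-yl)-1,3-dioxolan-4-yl]oxolan-3-ol
Product: 20 O-{(2S,5R)-2-{(1S)-1-[(tert-butyldimethylsilyl)oxy]ethyl}-5-[(4S,5R)-2,2-dimethyl-5-(prop-2-en-1-yl)-1,3-dioxolan-4-yl]oxolan-3-yl} 1H-imidazole-1-carbothioate
Conditions: 1,1'-thiocarbonyldiimidazole, 4-(dimethylamino)pyridine (cat.), toluene, 80 °C
Reagents that add atoms: 1,1'-thiocarbonyldiimidazole, S=C(n1ccnc1)n1ccnc1
Why: Neutral thioacylation is used in place of the NaH/CS2/MeI xanthate protocol, whose alkoxide could trigger silyl migration from the C11 oxygen to the C9 oxygen.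

Step 12
Reactants: 20 O-{(2S,5R)-2-{(1S)-1-[(tert-butyldimethylsilyl)oxy]ethyl}-5-[(4S,5R)-2,2-dimethyl-5-(prop-2-en-1-yl)-1,3-dioxolan-4-yl]oxolan-3-yl} 1H-imidazole-1-carbothioate
Product: 21 tert-butyl{(1S)-1-[(2S,5R)-5-[(4S,5R)-2,2-dimethyl-5-(prop-2-en-1-yl)-1,3-dioxolan-4-yl]oxolan-2-yl]ethoxy}dimethylsilane
Conditions: Bu3SnH (3 equiv), azobisisobutyronitrile (cat.), toluene, 100 °C
Reagents that add atoms: none
Why: Barton–McCombie deoxygenation: the stannyl radical adds to sulfur, the C9–O bond fragments and the secondary radical is quenched by Bu3SnH, used concentrated so that intermolecular hydrogen transfer outruns any intramolecular hydrogen shift.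

Step 13
Reactants: 21 tert-butyl{(1S)-1-[(2S,5R)-5-[(4S,5R)-2,2-dimethyl-5-(prop-2-en-1-yl)-1,3-dioxolan-4-yl]oxolan-2-yl]ethoxy}dimethylsilane
Product: 23 2-[(4R,5S)-5-{(2R,5S)-5-[(1S)-1-[(tert-butyldimethylsilyl)oxy]ethyl]oxolan-2-yl}-2,2-dimethyl-1,3-dioxolan-4-yl]acetaldehyde, via secondary ozonide 22 (not isolated)
Conditions: O3, CH2Cl2, −78 °C; then PPh3, −78 °C to rt; used crude
Reagents that add atoms: ozone, [O-][O+]=O
Why: Ozonolysis of the only alkene and reduction of ozonide 22 give the C3 aldehyde; the allyl group has served as a masked aldehyde, so no protecting group is removed here.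

Step 14
Reactants: 23 2-[(4R,5S)-5-{(2R,5S)-5-[(1S)-1-[(tert-butyldimethylsilyl)oxy]ethyl]oxolan-2-yl}-2,2-dimethyl-1,3-dioxolan-4-yl]acetaldehyde; 24 methyl 2-[bis(2,2,2-trifluoroethoxy)phosphoryl]acetate
Product: 25 methyl (2Z)-4-[(4R,5S)-5-{(2R,5S)-5-[(1S)-1-[(tert-butyldimethylsilyl)oxy]ethyl]oxolan-2-yl}-2,2-dimethyl-1,3-dioxolan-4-yl]but-2-enoate
Conditions: KN(SiMe3)2, 18-crown-6, THF, −78 °C
Reagents that add atoms: none
Why: Still–Gennari olefination: the electron-poor phosphonate under dissociating conditions eliminates fast from the kinetically formed adduct and should give the Z-enoate; −78 °C limits β-elimination of the β-alkoxy aldehyde.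

Step 15
Reactants: 25 methyl (2Z)-4-[(4R,5S)-5-{(2R,5S)-5-[(1S)-1-[(tert-butyldimethylsilyl)oxy]ethyl]oxolan-2-yl}-2,2-dimethyl-1,3-dioxolan-4-yl]but-2-enoate
Product: 26 methyl (2Z)-4-[(4R,5S)-5-{(2R,5S)-5-[(1S)-1-hydroxyethyl]oxolan-2-yl}-2,2-dimethyl-1,3-dioxolan-4-yl]but-2-enoate
Conditions: HF·pyridine, pyridine, THF, 0 °C to rt
Reagents that add atoms: none
Why: Fluoride cleaves the Si–O bond of the secondary silyl ether; the pyridine-buffered reagent is not basic, which protects the Z-enoate, and is mild enough for the acetonide.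

Step 16
Reactants: 26 methyl (2Z)-4-[(4R,5S)-5-{(2R,5S)-5-[(1S)-1-hydroxyethyl]oxolan-2-yl}-2,2-dimethyl-1,3-dioxolan-4-yl]but-2-enoate; 27 2-[bis(2,2,2-trifluoroethoxy)phosphoryl]acetic acid
Product: 28 methyl (2Z)-4-[(4R,5S)-5-{(2R,5S)-5-[(1S)-1-({2-[bis(2,2,2-trifluoroethoxy)phosphoryl]acetyl}oxy)ethyl]oxolan-2-yl}-2,2-dimethyl-1,3-dioxolan-4-yl]but-2-enoate
Conditions: EDC·HCl, 4-(dimethylamino)pyridine (cat.), CH2Cl2, 0 °C to rt
Reagents that add atoms: none
Why: Steglich-type carbodiimide esterification of the C11 hydroxyl, the only free hydroxyl because C5 and C6 are still tied in the acetonide; this is where the C11/C6 differentiation is secured.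

Step 17
Reactants: 28 methyl (2Z)-4-[(4R,5S)-5-{(2R,5S)-5-[(1S)-1-({2-[bis(2,2,2-trifluoroethoxy)phosphoryl]acetyl}oxy)ethyl]oxolan-2-yl}-2,2-dimethyl-1,3-dioxolan-4-yl]but-2-enoate; 29 4-[(tert-butyldimethylsilyl)oxy]benzaldehyde
Product: 30 methyl (2Z)-4-[(4R,5S)-5-{(2R,5S)-5-[(1S)-1-{[(2Z)-3-{4-[(tert-butyldimethylsilyl)oxy]phenyl}prop-2-enoyl]oxy}ethyl]oxolan-2-yl}-2,2-dimethyl-1,3-dioxolan-4-yl]but-2-enoate
Conditions: KN(SiMe3)2 (1.0 equiv), 18-crown-6, THF, −78 °C; then 29, −78 °C, dark
Reagents that add atoms: none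
Why: A second Horner–Wadsworth–Emmons reaction of the Still–Gennari type, now with the phosphonate on the substrate; aromatic aldehydes react with a strong Z preference, and no Z-acid ever has to be activated.

Step 18
Reactants: 30 methyl (2Z)-4-[(4R,5S)-5-{(2R,5S)-5-[(1S)-1-{[(2Z)-3-{4-[(tert-butyldimethylsilyl)oxy]phenyl}prop-2-enoyl]oxy}ethyl]oxolan-2-yl}-2,2-dimethyl-1,3-dioxolan-4-yl]but-2-enoate
Product: 31 methyl (2Z)-4-[(4R,5S)-5-{(2R,5S)-5-[(1S)-1-{[(2Z)-3-(4-hydroxyphenyl)prop-2-enoyl]oxy}ethyl]oxolan-2-yl}-2,2-dimethyl-1,3-dioxolan-4-yl]but-2-enoate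
Conditions: Bu4NF, AcOH (1:1), THF, 0 °C, dark
Reagents that add atoms: none
Why: Aryl silyl ethers are cleaved fast by buffered fluoride because phenoxide is a good leaving group; the acetic acid buffer keeps the medium non-basic for the two Z-esters.

Step 19
Reactants: 31 methyl (2Z)-4-[(4R,5S)-5-{(2R,5S)-5-[(1S)-1-{[(2Z)-3-(4-hydroxyphenyl)prop-2-enoyl]oxy}ethyl]oxolan-2-yl}-2,2-dimethyl-1,3-dioxolan-4-yl]but-2-enoate
Product: 33 (1S)-1-[(2S,5R)-5-{(S)-hydroxy[(2R)-6-oxo-3,6-dihydro-2H-pyran-2-yl]methyl}oxolan-2-yl]ethyl (2Z)-3-(4-hydroxyphenyl)prop-2-enoate (CNP0417147.1), via dihydroxy ester 32 (not isolated)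
Conditions: CF3CO2H/H2O (9:1), CH2Cl2, 0 °C to rt, dark
Reagents that add atoms: none
Why: Aqueous acid hydrolyses the acetonide to diol 32; the C5 hydroxyl then attacks the Z-configured methyl ester, the six-membered ring being favoured over the seven-membered one from C6–OH, which closes the lactone and leaves the C6 hydroxyl free.

## Compound list

1 | 2-deoxy-L-ribose | OC[C@H](O)[C@H](O)CC=O | starting material
2 | 3,4-O-isopropylidene-2-deoxy-L-erythro-pentopyranose | OC1C[C@H]2OC(C)(C)O[C@H]2CO1 | intermediate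
3 | [(4S,5R)-2,2-dimethyl-5-(prop-2-en-1-yl)-1,3-dioxolan-4-yl]methanol | C=CC[C@H]1OC(C)(C)O[C@H]1CO | intermediate
4 | bromoacetic acid | OC(=O)CBr | starting material
5 | 2-{[(4S,5R)-2,2-dimethyl-5-(prop-2-en-1-yl)-1,3-dioxolan-4-yl]methoxy}acetic acid | C=CC[C@H]1OC(C)(C)O[C@H]1COCC(=O)O | intermediate
6 | (R)-4-benzyl-1,3-oxazolidin-2-one | O=C1N[C@H](Cc2ccccc2)CO1 | starting material
7 | mixed pivalic anhydride of 5 | C=CC[C@H]1OC(C)(C)O[C@H]1COCC(=O)OC(=O)C(C)(C)C | intermediate (not isolated)
8 | N-glycolyl oxazolidinone (name as in step 4) | C=CC[C@H]1OC(C)(C)O[C@H]1COCC(=O)N1C(=O)OC[C@H]1Cc1ccccc1 | intermediate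
9 | acetaldehyde | CC=O | starting material
10 | dibutylboron Z-enolate of 8 | C=CC[C@H]1OC(C)(C)O[C@H]1CO/C=C(\OB(CCCC)CCCC)N1C(=O)OC[C@H]1Cc1ccccc1 | intermediate (not isolated)
11 | dibutylboron aldolate of 12 | C[C@H](OB(CCCC)CCCC)[C@@H](OC[C@@H]1OC(C)(C)O[C@@H]1CC=C)C(=O)N1C(=O)OC[C@H]1Cc1ccccc1 | intermediate (not isolated)
12 | syn-aldol adduct, (2R,3S)-3-hydroxybutanoyl imide (name as in step 5) | C[C@H](O)[C@@H](OC[C@@H]1OC(C)(C)O[C@@H]1CC=C)C(=O)N1C(=O)OC[C@H]1Cc1ccccc1 | intermediate
13 | silyl ether of 12 (name as in step 6) | C[C@H](O[Si](C)(C)C(C)(C)C)[C@@H](OC[C@@H]1OC(C)(C)O[C@@H]1CC=C)C(=O)N1C(=O)OC[C@H]1Cc1ccccc1 | intermediate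
14 | peroxy acid corresponding to 15 | C[C@H](O[Si](C)(C)C(C)(C)C)[C@@H](OC[C@@H]1OC(C)(C)O[C@@H]1CC=C)C(=O)OO | intermediate (not isolated)
15 | (2R,3S)-3-[(tert-butyldimethylsilyl)oxy]-2-{[(4S,5R)-2,2-dimethyl-5-(prop-2-en-1-yl)-1,3-dioxolan-4-yl]methoxy}butanoic acid | C[C@H](O[Si](C)(C)C(C)(C)C)[C@@H](OC[C@@H]1OC(C)(C)O[C@@H]1CC=C)C(=O)O | intermediate
16 | mixed isobutyl carbonic anhydride of 15 | C[C@H](O[Si](C)(C)C(C)(C)C)[C@@H](OC[C@@H]1OC(C)(C)O[C@@H]1CC=C)C(=O)OC(=O)OCC(C)C | intermediate (not isolated)
17 | α-alkoxy diazoketone (name as in step 8) | C[C@H](O[Si](C)(C)C(C)(C)C)[C@@H](OC[C@@H]1OC(C)(C)O[C@@H]1CC=C)C(=O)C=[N+]=[N-] | intermediate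
18 | cis-2,5-disubstituted oxolan-3-one (name as in step 9) | C[C@H](O[Si](C)(C)C(C)(C)C)[C@@H]1C(=O)C[C@H]([C@@H]2OC(C)(C)O[C@@H]2CC=C)O1 | intermediate
19 | oxolan-3-ol (name as in step 10) | C[C@H](O[Si](C)(C)C(C)(C)C)[C@@H]1C(O)C[C@H]([C@@H]2OC(C)(C)O[C@@H]2CC=C)O1 | intermediate
20 | imidazole-1-carbothioate of 19 | C[C@H](O[Si](C)(C)C(C)(C)C)[C@@H]1C(OC(=S)n2ccnc2)C[C@H]([C@@H]2OC(C)(C)O[C@@H]2CC=C)O1 | intermediate
21 | cis-2,5-disubstituted oxolane (name as in step 12) | C[C@H](O[Si](C)(C)C(C)(C)C)[C@@H]1CC[C@H]([C@@H]2OC(C)(C)O[C@@H]2CC=C)O1 | intermediate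
22 | secondary ozonide (1,2,4-trioxolane) of 21 | C[C@H](O[Si](C)(C)C(C)(C)C)[C@@H]1CC[C@H]([C@@H]2OC(C)(C)O[C@@H]2CC3OCOO3)O1 | intermediate (not isolated)
23 | C3 aldehyde (name as in step 13) | C[C@H](O[Si](C)(C)C(C)(C)C)[C@@H]1CC[C@H]([C@@H]2OC(C)(C)O[C@@H]2CC=O)O1 | intermediate
24 | methyl 2-[bis(2,2,2-trifluoroethoxy)phosphoryl]acetate | COC(=O)CP(=O)(OCC(F)(F)F)OCC(F)(F)F | starting material
25 | methyl Z-enoate, C11 silyl ether (name as in step 14) | C[C@H](O[Si](C)(C)C(C)(C)C)[C@@H]1CC[C@H]([C@@H]2OC(C)(C)O[C@@H]2C/C=C\C(=O)OC)O1 | intermediate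
26 | methyl Z-enoate, C11 alcohol (name as in step 15) | C[C@H](O)[C@@H]1CC[C@H]([C@@H]2OC(C)(C)O[C@@H]2C/C=C\C(=O)OC)O1 | intermediate
27 | 2-[bis(2,2,2-trifluoroethoxy)phosphoryl]acetic acid | OC(=O)CP(=O)(OCC(F)(F)F)OCC(F)(F)F | starting material
28 | C11 phosphonoacetate (name as in step 16) | C[C@H](OC(=O)CP(=O)(OCC(F)(F)F)OCC(F)(F)F)[C@@H]1CC[C@H]([C@@H]2OC(C)(C)O[C@@H]2C/C=C\C(=O)OC)O1 | intermediate
29 | 4-[(tert-butyldimethylsilyl)oxy]benzaldehyde | O=Cc1ccc(O[Si](C)(C)C(C)(C)C)cc1 | starting material
30 | Z-coumarate, aryl silyl ether (name as in step 17) | C[C@H](OC(=O)/C=C\c1ccc(O[Si](C)(C)C(C)(C)C)cc1)[C@@H]1CC[C@H]([C@@H]2OC(C)(C)O[C@@H]2C/C=C\C(=O)OC)O1 | intermediate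
31 | Z-coumarate, free phenol (name as in step 18) | C[C@H](OC(=O)/C=C\c1ccc(O)cc1)[C@@H]1CC[C@H]([C@@H]2OC(C)(C)O[C@@H]2C/C=C\C(=O)OC)O1 | intermediate
32 | methyl (2Z,5R,6R)-5,6-dihydroxy-6-[(2R,5S)-5-[(1S)-1-{[(2Z)-3-(4-hydroxyphenyl)prop-2-enoyl]oxy}ethyl]oxolan-2-yl]hex-2-enoate | C[C@H](OC(=O)/C=C\c1ccc(O)cc1)[C@@H]1CC[C@H]([C@H](O)[C@H](O)C/C=C\C(=O)OC)O1 | intermediate (not isolated)
33 | CNP0417147.1 (name as in step 19) | C[C@H](OC(=O)/C=C\c1ccc(O)cc1)[C@@H]1CC[C@H]([C@H](O)[C@H]2CC=CC(=O)O2)O1 | target

## Step count and least certain steps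

Total: 19 steps. Longest linear sequence: 19 steps, from 1 to 33; all other inputs are purchased.

**Step 9 (key step).** The C7–H bonds are inductively deactivated by the C6 acetal oxygen, so insertion may be slow. Carbene dimerisation, 1,6-insertion at C6–H, ylide formation at the acetal oxygen, or silyl transfer from the C11 ether to the carbene could then take over.

Fallback (sets out from 3, returns at 21): the C7–C8 bond is made by recombination of an oxocarbenium ion with an aluminium enolate (Petasis–Ferrier rearrangement), which does not depend on the hydridic character of C7–H. Oxidation of 3 (Dess–Martin periodinane, NaHCO3, CH2Cl2) would give (4R,5R)-2,2-dimethyl-5-(prop-2-en-1-yl)-1,3-dioxolane-4-carbaldehyde F1. Commercial O-benzyl-D-threonine would be diazotised (NaNO2, aq. H2SO4; retention by double inversion) to (2R,3S)-3-(benzyloxy)-2-hydroxybutanoic acid F2. Silylation (Me3SiCl, Et3N) would give its bis(trimethylsilyl) derivative F3, and condensation with F1 (Me3SiOTf cat., CH2Cl2, −78 °C) the cis-2,5-disubstituted 1,3-dioxolan-4-one F4. Methylenation of the lactone carbonyl with Cp2TiMe2 (toluene, 65 °C) would give the 4-methylene-1,3-dioxolane F5. iBu3Al (CH2Cl2, −78 °C to rt) should then open the acetal, close C7–C8 with the cis-2,5 arrangement and reduce the ketone to the tetrahydrofuran-3-ol F6. Deoxygenation as in steps 11 and 12 would pass through the imidazole-1-carbothioate F7 to the benzyl ether F8. Lithium 4,4'-di-tert-butylbiphenylide (THF, −78 °C), which spares the terminal alkene, would give the C11 alcohol F9, and silylation (TBSCl, imidazole, DMF) returns to 21.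

**Step 12.** The C9 radical may abstract the C5 hydrogen of the dioxolane through a six-membered transition state before it meets the stannane. This would scramble C5 or open the acetal.

Fallback (sets out from 19, returns at 21): the oxygen is removed by a polar displacement in place of the radical chain. 19 would be converted (Tf2O, pyridine, CH2Cl2, −20 °C) into the C9 trifluoromethanesulfonate F10, and LiEt3BH (THF, 0 °C) would displace the sulfonate by hydride to give 21.

**Step 17.** Addition to the electron-rich aldehyde is slow, which may let the adducts equilibrate and erode the Z preference. The base may also deprotonate the γ-position of the methyl Z-enoate.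

Fallback (sets out from 26, returns at 30): the Z-alkene is made by semi-hydrogenation of an alkyne. Commercial tert-butyl(4-ethynylphenoxy)dimethylsilane would be carboxylated (n-BuLi, THF, −78 °C; CO2) to 3-{4-[(tert-butyldimethylsilyl)oxy]phenyl}prop-2-ynoic acid F11. Esterification with 26 (EDC·HCl, 4-(dimethylamino)pyridine) would give the propiolate F12. Hydrogenation (H2, Pd/CaCO3 poisoned with Pb(OAc)2, quinoline, EtOAc) delivers cis hydrogen to the alkyne only and returns to 30.

**Step 19.** Protic acid may isomerise the p-hydroxycinnamate from Z to E, the acetal may hydrolyse incompletely, or the freed C6 hydroxyl may add to the enoate in conjugate fashion in place of lactonisation.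

Fallback (sets out from 28, returns at 33): the acid step is moved ahead of the cinnamate, so the Z-cinnamate never meets acid. 28 would be treated with CF3CO2H/H2O to remove the acetonide and close the lactone, giving the lactone phosphonoacetate F13 with a free C6 hydroxyl. Olefination with 29 (KN(SiMe3)2, 18-crown-6, THF, −78 °C; the phosphonate is far more acidic than the hydroxyl) would give the aryl silyl ether F14. HF·pyridine buffered with pyridine removes the silyl group and gives 33.

## Further compounds

F1 | step 9 | (4R,5R)-2,2-dimethyl-5-(prop-2-en-1-yl)-1,3-dioxolane-4-carbaldehyde | C=CC[C@H]1OC(C)(C)O[C@H]1C=O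
F2 | step 9 | (2R,3S)-3-(benzyloxy)-2-hydroxybutanoic acid | C[C@H](OCc1ccccc1)[C@@H](O)C(=O)O
F3 | step 9 | trimethylsilyl (2R,3S)-3-(benzyloxy)-2-[(trimethylsilyl)oxy]butanoate | C[C@H](OCc1ccccc1)[C@@H](O[Si](C)(C)C)C(=O)O[Si](C)(C)C
F4 | step 9 | cis-2,5-disubstituted 1,3-dioxolan-4-one (ring C2 carries the allyl-dioxolane, ring C5 the (1S)-1-(benzyloxy)ethyl group) | C[C@H](OCc1ccccc1)[C@H]1O[C@@H]([C@@H]2OC(C)(C)O[C@@H]2CC=C)OC1=O
F5 | step 9 | 4-methylene-1,3-dioxolane from F4 | C[C@H](OCc1ccccc1)[C@H]1O[C@@H]([C@@H]2OC(C)(C)O[C@@H]2CC=C)OC1=C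
F6 | step 9 | cis-2,5-disubstituted tetrahydrofuran-3-ol, C11 benzyl ether | C[C@H](OCc1ccccc1)[C@@H]1C(O)C[C@H]([C@@H]2OC(C)(C)O[C@@H]2CC=C)O1
F7 | step 9 | imidazole-1-carbothioate of F6 | C[C@H](OCc1ccccc1)[C@@H]1C(OC(=S)n2ccnc2)C[C@H]([C@@H]2OC(C)(C)O[C@@H]2CC=C)O1
F8 | step 9 | cis-2,5-disubstituted oxolane, C11 benzyl ether | C[C@H](OCc1ccccc1)[C@@H]1CC[C@H]([C@@H]2OC(C)(C)O[C@@H]2CC=C)O1
F9 | step 9 | (1S)-1-[(2S,5R)-5-[(4S,5R)-2,2-dimethyl-5-(prop-2-en-1-yl)-1,3-dioxolan-4-yl]oxolan-2-yl]ethanol | C[C@H](O)[C@@H]1CC[C@H]([C@@H]2OC(C)(C)O[C@@H]2CC=C)O1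
F10 | step 12 | C9 trifluoromethanesulfonate of 19 | C[C@H](O[Si](C)(C)C(C)(C)C)[C@@H]1C(OS(=O)(=O)C(F)(F)F)C[C@H]([C@@H]2OC(C)(C)O[C@@H]2CC=C)O1
F11 | step 17 | 3-{4-[(tert-butyldimethylsilyl)oxy]phenyl}prop-2-ynoic acid | OC(=O)C#Cc1ccc(O[Si](C)(C)C(C)(C)C)cc1
F12 | step 17 | C11 arylpropiolate of 26 | C[C@H](OC(=O)C#Cc1ccc(O[Si](C)(C)C(C)(C)C)cc1)[C@@H]1CC[C@H]([C@@H]2OC(C)(C)O[C@@H]2C/C=C\C(=O)OC)O1
F13 | step 19 | lactone with free C6 hydroxyl and C11 phosphonoacetate | C[C@H](OC(=O)CP(=O)(OCC(F)(F)F)OCC(F)(F)F)[C@@H]1CC[C@H]([C@H](O)[C@H]2CC=CC(=O)O2)O1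
F14 | step 19 | aryl tert-butyldimethylsilyl ether of 33 | C[C@H](OC(=O)/C=C\c1ccc(O[Si](C)(C)C(C)(C)C)cc1)[C@@H]1CC[C@H]([C@H](O)[C@H]2CC=CC(=O)O2)O1
A1 | alternative 1 | 7-oxabicyclo[2.2.1]hept-2-ene (meso) | C1=CC2CCC1O2
A2 | alternative 1 | 4-(4-methoxybenzyloxy)but-1-ene | C=CCCOCc1ccc(OC)cc1
A3 | alternative 1 | (2R,5S)-2-[(E)-4-(4-methoxybenzyloxy)but-1-enyl]-5-vinyltetrahydrofuran | C=C[C@@H]1CC[C@H](/C=C/CCOCc2ccc(OC)cc2)O1
A4 | alternative 2 | N-[(2E,6E)-octa-2,6-dienoyl]bornane-10,2-sultam | C/C=C/CC/C=C/C(=O)N1[C@H]2C[C@@H]3CC[C@@]2(CS1(=O)=O)C3(C)C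
A5 | alternative 2 | cis-tetrahydrofuran diol N-acyl sultam (C6 S, C7 R, C10 S, C11 S) | C[C@H](O)[C@@H]1CC[C@H]([C@H](O)C(=O)N2[C@H]3C[C@@H]4CC[C@@]3(CS2(=O)=O)C4(C)C)O1
A6 | alternative 3 | tetrahydrofuran C5 aldehyde with C6 silyl ether and C11 4-methoxybenzyl ether | C[C@H](OCc1ccc(OC)cc1)[C@@H]1CC[C@H]([C@H](O[Si](C)(C)C(C)(C)C)C=O)O1
A7 | alternative 3 | (E)-1-methoxybuta-1,3-diene | CO/C=C/C=C
A8 | alternative 3 | cis-2-methoxy-6-substituted 5,6-dihydro-2H-pyran (masked lactone) | C[C@H](OCc1ccc(OC)cc1)[C@@H]1CC[C@H]([C@H](O[Si](C)(C)C(C)(C)C)[C@H]2CC=C[C@@H](OC)O2)O1
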